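**Retrosynthetic overview**
1. Cut the C12'–C15 bond: the target comes from diene butenolide 21 (nucleophile through C15) and carbonate 19 (electrophile at C12'), both made from one allylic alcohol 18.
2. 18 comes from the C12 aldehyde 15 and furan-2(5H)-one; both butenolide rings are bought, not built.
3. 15 comes from allyl decalin 11 by reduction, acetonide formation and cleavage of the vinyl group.
4. Rings A and B of each half form together in one oxidative radical bicyclisation of the acyclic β-keto ester 10. This is the only ring-forming step; it sets C4, C5, C9, C10 and the exocyclic methylene.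
5. 10 comes from geranyl chloride, vinylmagnesium bromide and 2-methylacetoacetate carried on a recoverable 8-phenylmenthyl auxiliary.

Numbering of atoms follows andrographolide (labdane) numbering; primed atoms belong to the half that carries the C12' stereocentre. The target is the (12'S,15R) isomer.

Assumption: the face shielded by the 8-phenylmenthyl ester in the non-chelated radical is taken as the mirror image of the (1R,2S,5R)-auxiliary → 5α,10β-series correlation, so the (1S,2R,5S)-auxiliary is used for the ent series; the alkaloid catalyst in step 13 is chosen to deliver 12'S.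

**Step 1**
Reactants: 1 geranyl chloride; 2 vinylmagnesium bromide
Product: 3 (4E)-5,9-dimethyldeca-1,4,8-triene
Conditions: Li2CuCl4 (3 mol %), THF, −20 → 0 °C
Reagents that add atoms: none
Why: Copper-catalysed allyl–vinyl Grignard cross-coupling (Kochi type) proceeds by SN2 attack at the primary allylic chloride, so the E alkene is kept and a skipped diene results.

**Step 2**
Reactants: 3 (4E)-5,9-dimethyldeca-1,4,8-triene
Product: 4 (2E,6E)-2,6-dimethyldeca-2,6,9-trien-1-ol
Conditions: SeO2 (0.3 equiv), t-BuOOH (3 equiv), salicylic acid (10 mol %), CH2Cl2, 0 → 25 °C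
Reagents that add atoms: tert-butyl hydroperoxide, CC(C)(C)OO (stoichiometric oxygen source); selenium dioxide, O=[Se]=O (catalytic oxygen-transfer agent)
Why: Catalytic selenium dioxide allylic oxidation (ene reaction then [2,3]-shift) attacks the terminal trisubstituted alkene at its E-methyl group, giving the E allylic alcohol.

**Step 3**
Reactants: 4 (2E,6E)-2,6-dimethyldeca-2,6,9-trien-1-ol
Product: 5 (2E,6E)-1-bromo-2,6-dimethyldeca-2,6,9-triene
Conditions: CBr4, PPh3, CH2Cl2, 0 °C
Reagents that add atoms: tetrabromomethane, BrC(Br)(Br)Br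
Why: Appel bromination displaces the oxyphosphonium by SN2 at 0 °C without allylic transposition or loss of alkene geometry.

**Step 4**
Reactants: 6 ethyl 2-methyl-3-oxobutanoate; 7 (1S,2R,5S)-8-phenylmenthol
Product: 8 (1S,2R,5S)-8-phenylmenthyl 2-methyl-3-oxobutanoate
Conditions: 4-(dimethylamino)pyridine (20 mol %), toluene, reflux with removal of EtOH
Reagents that add atoms: none
Why: Amine-catalysed transesterification of a β-keto ester through the acylketene works with hindered secondary alcohols; the α-centre is an irrelevant epimer mixture that is destroyed in step 6.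

**Step 5**
Reactants: 8 (1S,2R,5S)-8-phenylmenthyl 2-methyl-3-oxobutanoate; 5 (2E,6E)-1-bromo-2,6-dimethyldeca-2,6,9-triene
Product: 10 (1S,2R,5S)-8-phenylmenthyl (6E,10E)-2,6,10-trimethyl-3-oxotetradeca-6,10,13-trienoate, via sodium lithium dienolate 9 (not isolated)
Conditions: NaH, THF, 0 °C; n-BuLi, 0 °C; then 5, −78 → 0 °C; dilute HCl
Reagents that add atoms: none
Why: Weiler dianion alkylation: the more reactive terminal carbanion of the β-keto ester dianion attacks the allylic bromide by SN2, and the substrate has no competing acidic site.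

**Step 6 (key step)**
Reactants: 10 (1S,2R,5S)-8-phenylmenthyl (6E,10E)-2,6,10-trimethyl-3-oxotetradeca-6,10,13-trienoate
Product: 11 8-phenylmenthyl 3-oxo-9-allyl decalin 19-ester (trans-decalin; C4 ester axial and cis to the C10 methyl; C4 methyl equatorial; 9-allyl equatorial; 8(17)-exocyclic methylene)
Conditions: Mn(OAc)3·2H2O (2.2 equiv), Cu(OAc)2·H2O (1 equiv), degassed AcOH, 25 °C, 0.02 M
Reagents that add atoms: none
Why: In this oxidative free-radical polyene bicyclisation trivalent manganese generates the α-keto ester radical, which closes rings A and B by two 6-endo additions through a chair–chair transition state (E,E geometry gives the trans ring fusion and equatorial C9 allyl, and the ester ends up axial), divalent copper oxidises the tertiary C8 radical to the less substituted exocyclic alkene, and the phenyl ring of the auxiliary shields one face of the planar radical to set the absolute configuration.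

**Step 7**
Reactants: 11 8-phenylmenthyl 3-oxo-9-allyl decalin 19-ester
Product: 12 9-allyl decalin 3,19-diol (3-OH equatorial; C3, C4, C5, C9, C10 as in andrographolide)
Conditions: LiAlH4, THF, 0 → 65 °C; Fieser work-up
Reagents that add atoms: none
Why: Hydride reduction delivers hydride to the C3 ketone axially, from the face opposite the axial C4 ester and the C10 methyl, giving the equatorial alcohol; the hindered ester is reduced to the C19 hydroxymethyl group and the auxiliary is recovered.

**Step 8**
Reactants: 12 9-allyl decalin 3,19-diol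
Product: 13 3,19-O-isopropylidene 9-allyl decalin
Conditions: 2,2-dimethoxypropane, pyridinium p-toluenesulfonate (5 mol %), CH2Cl2, 25 °C
Reagents that add atoms: 2,2-dimethoxypropane, COC(C)(C)OC
Why: Acid-catalysed transacetalisation closes the six-membered acetonide on the cis-disposed 1,3-diol, the standard protection of the andrographolide 3,19-diol.

**Step 9**
Reactants: 13 3,19-O-isopropylidene 9-allyl decalin
Product: 15 3,19-O-isopropylidene C12 aldehyde, via vicinal diol 14 (not isolated)
Conditions: OsO4 (2 mol %), NaIO4 (4 equiv), 2,6-lutidine, dioxane/H2O 3:1, 25 °C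
Reagents that add atoms: osmium tetroxide, O=[Os](=O)(=O)=O (delivers the oxygen, catalytic); sodium periodate, [Na+].[O-]I(=O)(=O)=O (stoichiometric reoxidant and cleaving agent)
Why: Lemieux–Johnson cleavage takes the unhindered monosubstituted vinyl group in preference to the exocyclic 8(17)-methylene, which is screened by C9 and the C10 methyl, as in side-chain degradations of 8(17)-labdadienes.

**Step 10**
Reactants: 15 3,19-O-isopropylidene C12 aldehyde; 16 furan-2(5H)-one
Product: 18 3,19-O-isopropylidene-14-deoxy-12-hydroxyandrographolide (12-epimer mixture), via selanyl aldol adduct 17 (not isolated)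
Conditions: PhSeH, n-BuLi, THF, −78 °C; 16 then 15, −78 °C; AcOH; then 30 % H2O2, pyridine, CH2Cl2, 0 → 25 °C
Reagents that add atoms: none
Why: Selenolate-induced Morita–Baylis–Hillman surrogate: conjugate addition of PhSeLi to the butenolide gives a lactone enolate that adds to the aldehyde, and selenoxide syn-elimination restores the C13=C14 bond; the C12 carbinol configuration is lost again in steps 12 and 13.

**Step 11**
Reactants: 18 3,19-O-isopropylidene-14-deoxy-12-hydroxyandrographolide
Product: 19 12-O-tert-butoxycarbonyl derivative of 18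
Conditions: Boc2O, 4-(dimethylamino)pyridine (10 mol %), CH2Cl2, 0 °C
Reagents that add atoms: di-tert-butyl dicarbonate, CC(C)(C)OC(=O)OC(=O)OC(C)(C)C
Why: Standard acylation of a Morita–Baylis–Hillman alcohol to its allylic tert-butyl carbonate, which later releases its own base (tert-butoxide) on ionisation.

**Step 12**
Reactants: 18 3,19-O-isopropylidene-14-deoxy-12-hydroxyandrographolide
Product: 21 3,19-O-isopropylidene-14-deoxy-11,12-didehydroandrographolide (11E), via mesylate 20 (not isolated)
Conditions: MsCl, Et3N, CH2Cl2, −20 °C; then 1,8-diazabicyclo[5.4.0]undec-7-ene, 0 → 25 °C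
Reagents that add atoms: none
Why: Mesylation followed by base-mediated 1,2-elimination (E2 or E1cB through the furanolate) gives the conjugated dienyl lactone, and the E C11=C12 alkene is favoured because it keeps the bulky decalin trans to the lactone.

**Step 13**
Reactants: 19 12-O-tert-butoxycarbonyl derivative of 18 (1.2 equiv); 21 3,19-O-isopropylidene-14-deoxy-11,12-didehydroandrographolide
Product: 22 bis-acetonide of the target (3,19:3',19'-di-O-isopropylidene; 12'S,15R)
Conditions: hydroquinine or hydroquinidine 1,4-phthalazinediyl diether (10 mol %, whichever pseudoenantiomer leads to 12'S), 4 Å molecular sieves, PhCF3, 25 °C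
Reagents that add atoms: none
Why: Proposed new method: the tertiary amine adds SN2' at C14' of 19 with loss of CO2 and tert-butoxide, the tert-butoxide deprotonates C15 of 21, and the resulting 2-oxidofuran attacks C12' of the chiral allyl ammonium through its γ-carbon in a second SN2' step that restores the C13'=C14' butenolide; the alkaloid pocket sets C12', the open approach of the planar furanolate sets C15, and the (12'S,15R) isomer is separated from minor diastereomers by chromatography; closest known type is the cinchona-alkaloid-catalysed asymmetric allylic alkylation of Morita–Baylis–Hillman carbonates with butenolides.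

**Step 14**
Reactants: 22 bis-acetonide of the target
Product: 23 target CNP0220272.2
Conditions: AcOH/H2O 7:3, 25 °C
Reagents that add atoms: none
Why: Mild aqueous acid hydrolysis removes both acetonides without isomerising the exocyclic alkenes or epimerising the base-sensitive C15 centre, as is usual for 3,19-O-isopropylidene andrographolides.

**Compound list**
1 | geranyl chloride, (2E)-1-chloro-3,7-dimethylocta-2,6-diene | CC(C)=CCC/C(C)=C/CCl | starting material
2 | vinylmagnesium bromide | C=C[Mg]Br | starting material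
3 | (4E)-5,9-dimethyldeca-1,4,8-triene | C=CC/C=C(C)/CCC=C(C)C | intermediate
4 | (2E,6E)-2,6-dimethyldeca-2,6,9-trien-1-ol | OC/C(C)=C/CC/C(C)=C/CC=C | intermediate
5 | (2E,6E)-1-bromo-2,6-dimethyldeca-2,6,9-triene | BrC/C(C)=C/CC/C(C)=C/CC=C | intermediate
6 | ethyl 2-methyl-3-oxobutanoate (racemic) | CCOC(=O)C(C)C(C)=O | starting material
7 | (+)-8-phenylmenthol, (1S,2R,5S)-5-methyl-2-(2-phenylpropan-2-yl)cyclohexan-1-ol | CC(C)(c1ccccc1)[C@H]1CC[C@H](C)C[C@@H]1O | starting material
8 | (1S,2R,5S)-8-phenylmenthyl 2-methyl-3-oxobutanoate (α-epimers) | CC(=O)C(C)C(=O)O[C@H]1C[C@@H](C)CC[C@@H]1C(C)(C)c1ccccc1 | intermediate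
9 | sodium lithium dienolate (dianion) of 8 | [Na+].[Li+].C=C([O-])C(C)=C([O-])O[C@H]1C[C@@H](C)CC[C@@H]1C(C)(C)c1ccccc1 | intermediate
10 | (1S,2R,5S)-8-phenylmenthyl (6E,10E)-2,6,10-trimethyl-3-oxotetradeca-6,10,13-trienoate (α-epimers) | C=CC/C=C(C)/CC/C=C(C)/CCC(=O)C(C)C(=O)O[C@H]1C[C@@H](C)CC[C@@H]1C(C)(C)c1ccccc1 | intermediate
11 | 8-phenylmenthyl 3-oxo-9-allyl decalin 19-ester (trans-decalin, axial C4 ester cis to C10 methyl, equatorial 9-allyl, 8(17)-methylene) | C=C1CC[C@@H]2[C@](C)(C(=O)O[C@H]3C[C@@H](C)CC[C@@H]3C(C)(C)c3ccccc3)C(=O)CC[C@@]2(C)[C@@H]1CC=C | intermediate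
12 | 9-allyl decalin 3,19-diol (ring stereocentres as in andrographolide, 3-OH equatorial) | C=C1CC[C@@H]2[C@](C)(CO)[C@H](O)CC[C@@]2(C)[C@@H]1CC=C | intermediate
13 | 3,19-O-isopropylidene derivative of 12 | C=C1CC[C@@H]2[C@]3(C)COC(C)(C)O[C@@H]3CC[C@@]2(C)[C@@H]1CC=C | intermediate
14 | 12,13-diol of 13 (C12 epimers) | C=C1CC[C@@H]2[C@]3(C)COC(C)(C)O[C@@H]3CC[C@@]2(C)[C@@H]1CC(O)CO | intermediate
15 | 3,19-O-isopropylidene C12 aldehyde (2-decalinyl-acetaldehyde) | C=C1CC[C@@H]2[C@]3(C)COC(C)(C)O[C@@H]3CC[C@@]2(C)[C@@H]1CC=O | intermediate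
16 | furan-2(5H)-one | O=C1OCC=C1 | starting material
17 | 12-hydroxy-14-(phenylselanyl) saturated lactone adduct (diastereomer mixture) | C=C1CC[C@@H]2[C@]3(C)COC(C)(C)O[C@@H]3CC[C@@]2(C)[C@@H]1CC(O)C4C(=O)OCC4[Se]c5ccccc5 | intermediate
18 | 3,19-O-isopropylidene-14-deoxy-12-hydroxyandrographolide (12-epimers) | C=C1CC[C@@H]2[C@]3(C)COC(C)(C)O[C@@H]3CC[C@@]2(C)[C@@H]1CC(O)C4=CCOC4=O | intermediate
19 | 12-O-tert-butoxycarbonyl derivative of 18 | C=C1CC[C@@H]2[C@]3(C)COC(C)(C)O[C@@H]3CC[C@@]2(C)[C@@H]1CC(OC(=O)OC(C)(C)C)C4=CCOC4=O | intermediate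
20 | 12-O-methanesulfonyl derivative of 18 | C=C1CC[C@@H]2[C@]3(C)COC(C)(C)O[C@@H]3CC[C@@]2(C)[C@@H]1CC(OS(C)(=O)=O)C4=CCOC4=O | intermediate
21 | 3,19-O-isopropylidene-14-deoxy-11,12-didehydroandrographolide (11E) | C=C1CC[C@@H]2[C@]3(C)COC(C)(C)O[C@@H]3CC[C@@]2(C)[C@@H]1/C=C/C4=CCOC4=O | intermediate
22 | 3,19:3',19'-di-O-isopropylidene derivative of the target (12'S,15R) | C=C1CC[C@@H]2[C@]3(C)COC(C)(C)O[C@@H]3CC[C@@]2(C)[C@@H]1/C=C/C4=C[C@H]([C@@H](C[C@@H]5C(=C)CC[C@@H]6[C@]7(C)COC(C)(C)O[C@@H]7CC[C@]65C)C8=CCOC8=O)OC4=O | intermediate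
23 | CNP0220272.2, C12'–C15-linked andrographolide dimer (12'S,15R) | C=C1CC[C@@H]2[C@](C)(CO)[C@H](O)CC[C@@]2(C)[C@@H]1/C=C/C1=C[C@H]([C@@H](C[C@@H]2C(=C)CC[C@@H]3[C@](C)(CO)[C@H](O)CC[C@]32C)C2=CCOC2=O)OC1=O | target

**Step count**
Total: 14 steps. Longest linear sequence: 12 steps (1, 2, 3, 5, 6, 7, 8, 9, 10, 11 or 12, 13, 14).

**Three steps most likely to fail, with fallbacks**

Step 6 (bicyclisation). One operation has to deliver the yield, the exocyclic alkene, the C4 quaternary centre and the auxiliary's facial sense together. The fallback separates these tasks and sets out from bromide 5. The dianion of (1R,2S,5R)-8-phenylmenthyl 3-oxobutanoate F1 (from (1R,2S,5R)-8-phenylmenthol and 2,2,6-trimethyl-4H-1,3-dioxin-4-one, xylene, 140 °C) is alkylated with 5 to give the α-unsubstituted (1R,2S,5R)-8-phenylmenthyl (6E,10E)-6,10-dimethyl-3-oxotetradeca-6,10,13-trienoate F2. F2 is cyclised under chelation control (Mn(OAc)3·2H2O, Cu(OAc)2·H2O, Yb(OTf)3, CF3CH2OH, 0 °C); the ytterbium-bound syn-dicarbonyl radical is shielded by the phenyl ring and should give the ent-series bicyclic β-keto ester lacking the C4 methyl group F3. C-methylation of F3 (K2CO3, MeI, acetone) from the face opposite the C10 methyl places the ester axial in the C4-methylated keto ester F4. LiAlH4 reduction of F4 comes back to the route at diol 12. This costs one extra step.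

Step 13 (union). Regiochemistry (C12' against C14', γ against α attack) and two new stereocentres depend on an untested catalyst–substrate pair. The fallback sets out from aldehyde 15 and diene 21 and forms the same bond by conjugate addition followed by dehydrogenation. Wittig reaction of 15 with 3-(triphenyl-λ5-phosphanylidene)oxolan-2-one (toluene, 80 °C) gives the (E)-α-alkylidene butyrolactone F5. Silylation of 21 (TIPSOTf, Et3N, CH2Cl2, 0 °C) gives the 2-(triisopropylsilyloxy)furan F6. A fluoride-triggered vinylogous Mukaiyama–Michael addition of F6 to F5 (Bu4N+ Ph3SiF2−, THF, −78 °C), with the lactone enolate trapped by PhSeBr, gives the α-phenylselanyl lactone adduct F7. Selenoxide elimination (H2O2, pyridine) installs the C13'=C14' bond and comes back to the route at 22 after separation of diastereomers.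

Step 10 (hydroxyalkylation of the butenolide). The tandem selenolate addition–aldol can suffer from retro-aldol or enolisation of the aldehyde. The fallback sets out from aldehyde 15 and makes the same C12–C13 bond with reversed polarity: Nozaki–Hiyama–Kishi coupling of 15 with commercial 3-bromofuran-2(5H)-one (CrCl2, NiCl2 2 mol %, DMF, 25 °C; divalent chromium, nickel-catalysed) gives 18 directly, where it rejoins the route; no new compound is made on the way.

**Further compounds**
F1 | step 6 | (1R,2S,5R)-8-phenylmenthyl 3-oxobutanoate | CC(=O)CC(=O)O[C@@H]1C[C@H](C)CC[C@H]1C(C)(C)c1ccccc1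
F2 | step 6 | (1R,2S,5R)-8-phenylmenthyl (6E,10E)-6,10-dimethyl-3-oxotetradeca-6,10,13-trienoate | C=CC/C=C(C)/CC/C=C(C)/CCC(=O)CC(=O)O[C@@H]1C[C@H](C)CC[C@H]1C(C)(C)c1ccccc1
F3 | step 6 | ent-series bicyclic β-keto ester lacking the C4 methyl group (C4 epimers) | C=C1CC[C@@H]2C(C(=O)O[C@@H]3C[C@H](C)CC[C@H]3C(C)(C)c3ccccc3)C(=O)CC[C@@]2(C)[C@@H]1CC=C
F4 | step 6 | C4-methylated keto ester with axial (1R,2S,5R)-8-phenylmenthyl ester | C=C1CC[C@@H]2[C@](C)(C(=O)O[C@@H]3C[C@H](C)CC[C@H]3C(C)(C)c3ccccc3)C(=O)CC[C@@]2(C)[C@@H]1CC=C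
F0 | step 10 | none | none
F5 | step 13 | (E)-α-alkylidene butyrolactone from 15 | C=C1CC[C@@H]2[C@]3(C)COC(C)(C)O[C@@H]3CC[C@@]2(C)[C@@H]1C/C=C4\CCOC4=O
F6 | step 13 | 2-(triisopropylsilyloxy)furan from 21 | C=C1CC[C@@H]2[C@]3(C)COC(C)(C)O[C@@H]3CC[C@@]2(C)[C@@H]1/C=C/c4ccoc4O[Si](C(C)C)(C(C)C)C(C)C
F7 | step 13 | α-phenylselanyl lactone adduct (C13' epimers) | C=C1CC[C@@H]2[C@]3(C)COC(C)(C)O[C@@H]3CC[C@@]2(C)[C@@H]1/C=C/C4=C[C@H]([C@@H](C[C@@H]5C(=C)CC[C@@H]6[C@]7(C)COC(C)(C)O[C@@H]7CC[C@]65C)C8([Se]c9ccccc9)CCOC8=O)OC4=O
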